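## The problem

Compound 35 is a (2S)-flavanone whose ring A is a pentasubstituted phloroglucinol: O1 on C8a, the acyl carbon on C4a, free hydroxyls on C5 and C7, hydrogen only on C6, and on C8 the chain C1''H2–C2''H(CH2CH=CMe2)–C7''H(CH3)–C8''H2OH, with (R) configuration at C2'' and C7''. The first task is regiochemical: the chain must sit at C8 and not at C6, and C-alkylation of a preformed phloroglucinol neither tells these positions apart nor works well with a β-branched primary electrophile. The second task is the vicinal pair C2''/C7''; being adjacent, one centre can set the other if both are held in a ring. The third is C2, which lies seven bonds from C2'' and cannot be influenced by the chain, so it needs catalyst control, and a wrong C2 isomer is a diastereomer that is hard to remove. The trisubstituted alkene excludes hydrogenolysis, strong Lewis acids and hot protic acid; the C2–O1 bond opens under base (retro-oxa-Michael, eased by the para-hydroxyl of ring B), so C2 must be made late and the last steps must be non-basic. The 5-OH is chelated to the C4 carbonyl, which is the one place where an alkyl ether can be removed selectively. The feature that opens the way is the pattern around C8: C8 carries carbon while C8a and C7 carry oxygen, so C7–C8 with its chain is an ynol ether, R–C≡C–O, and the remaining atoms C8a, C4a, C5 and C6, with oxygen on C8a and C5, are a 3-alkoxyvinylketene. Ring A can therefore be grown onto the finished chain in one pericyclic cascade that delivers the three oxygens as three different functional groups.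

## Retrosynthesis

**35 ⇒ 34 ⇒ 33.** The O–Si bonds at C7, C4' and C8'' and the O–ethyl bond at C5 are cut. The ethyl ether is removed first by chelation-directed iodide cleavage, which cannot touch the unchelated ring-B methyl ether. The three silyl ethers go last with buffered fluoride, so the free 4'-phenol never meets base. This asks only that the Lewis acid leave C2 and the alkene alone.

**33 ⇒ 28 + 32.** The C2–C1' bond is cut. The neighbouring cut, O1–C2 closure of a 2'-hydroxychalcone, has no dependable asymmetric version for an unactivated chalcone. Conjugate arylation of a chromone sets C2 under ligand control on a flat precursor. Chromone 28 has no C2 stereocentre, and ring B becomes the simple boronic acid 32. The forward step must deliver an ortho-substituted, electron-rich aryl group to one face of C2.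

**28 ⇒ 26 ⇒ 24 ⇒ 23.** The O1–C2 and C2–C3 bonds are cut (C2 is a one-carbon unit from an amide acetal, via enaminone 27), then the C4a–C4 bond. The acetyl group is introduced through aryllithium 25 by directed metalation rather than Friedel–Crafts acylation, which the alkene and silyl ethers would not survive. The methoxymethyl ether 24 makes C4a–H the only ring hydrogen between two coordinating alkoxy groups. It is removed by the same acid that closes ring C, which is why the primary alcohol carries the acid-stable tert-butyldiphenylsilyl group.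

**23 ⇒ 17 + 18.** Three ring bonds are cut: C8a–C8, C6–C7 and C8a–C4a. Ring A is traced back to siloxyalkyne 17, which holds the whole chain, and 3-ethoxycyclobutenone 18. Any cut that attaches the chain to an existing arene has to solve the 6- versus 8-position problem with protecting groups. This one solves it by construction and gives OH (C8a), silyl ether (C7) and ethyl ether (C5) already distinguished. The ethyl group of 18 is accepted as a spectator because it ends up peri to the carbonyl. The forward reaction must tolerate the alkene and both silyl ethers under neutral heating.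

**17 ⇒ 14 ⇒ 13 ⇒ 12 ⇒ 10.** The C–O bond of the ynol ether is cut (oxidation of an acetylide), then the terminal alkyne carbon (one-carbon homologation of aldehyde 13), then the oxygen of 12 (anti-Markovnikov hydration of a vinyl group). The C1'' arm is carried as a vinyl group and not as an ester arm from a malonate-type nucleophile. An ester would compete with the lactone in the hydride reduction below, and it would be attacked by the alkoxide set free in the Wittig step to give a rearranged lactone.

**10 ⇒ 9 ⇒ 8 ⇒ 7 ⇒ 6.** The prenyl C=C bond is cut (lactol Wittig), then the C2''–vinyl bond (conjugate addition to unsaturated lactone 6). The ring lets C7'' control C2'': the nucleophile enters trans to the methyl group. The roles of the two arms are fixed by this. The trans nucleophile must become C1'' and the ring CH2–C=O must become the prenyl arm; the reverse assignment would need a cis addition.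

**6 ⇒ 4 ⇒ 3 ⇒ 2 ⇒ 1.** The lactone C–O bond and the (Z)-alkene are cut back to aldehyde 3 and the chiral-pool hydroxy ester 1. The ester carbon of 1 becomes C2'' and its CH2OH stays C8'', which requires the (S) enantiomer. The forward steps must keep the α-stereocentre of 3 intact and give the Z geometry.

**32 ⇒ 30 ⇒ 29.** The C–B bond is cut back to bromide 30 and bromophenol 29, with a silyl group on the phenol.

## Roads not taken

**Alternative 1: three-component conjugate methylation–aldol on a butenolide.**
- **Cut:** C7''–CH3 and C1''–C2''.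
- **Forward step:** Cu(OTf)2 with a chiral phosphoramidite adds Me2Zn to furan-2(5H)-one A2, and the zinc enolate is trapped by ring-A aldehyde A3 to give lactone carbinol A1.
- **Merits:** both chain centres come from achiral materials in one catalytic operation, with the trans relation built in. For the diad alone this is clearly shorter than the seven steps the chosen plan spends to reach 7.
- **Weak points:** enantioselective methyl transfer to the five-membered lactone is the least reliable member of its class. The 2,6-disubstituted, electron-rich A3 is a poor and reversible aldol acceptor. The benzylic carbinol of A1 must be deoxygenated beside acetal protecting groups. The lactone carbonyl sits directly on C2'', so the prenyl arm needs an extra one-carbon homologation. Ring A arrives symmetric, so ring C can later close through either oxygen flanking the acyl group and the 6-/8-alkyl question returns.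
- **Comparison:** the chosen plan sets regiochemical certainty in ring A and a chiral-pool C7'' against this, and pays for it with a longer chain synthesis.

**Alternative 2: palladium aryl ether closure of a stereodefined diol.**
- **Cut:** O1–C8a.
- **Forward step:** Pd(OAc)2, a bulky di-tert-butylbiarylphosphine and Cs2CO3 couple the C2 hydroxyl of anti-diol bromide A5 with C8a to give flavan-4-ol A4.
- **Merits:** C2 is set as a carbinol by well-understood acyclic methods and never passes through a chalcone–flavanone equilibrium. No hindered, electron-rich boronic acid is needed. In robustness of the C2 centre this road is as good as or better than the chosen one.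
- **Weak points:** the bromide is flanked on both sides and sits on an electron-rich ring, so oxidative addition is slow. The secondary benzylic alkoxide on palladium can undergo β-hydride elimination. The C4 stereocentre is made only to be oxidised away. Three acetal groups must finally be removed with acid beside the alkene. The hexasubstituted ring A of A5, with bromine at C8a and the chain at C8, still has to be assembled regioselectively, so the central problem is moved and not solved.
- **Comparison:** the chosen plan makes ring A and its oxygen pattern in one step and needs no redundant stereocentre or late oxidation.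

**Alternative 3: carbenoid C–H insertion closes ring C at C2–C3.**
- **Cut:** C2–C3.
- **Forward step:** Rh2(PTTL)4, dirhodium tetrakis[N-phthaloyl-tert-leucinate] (divalent rhodium), as the antipode that gives 2S, decomposes diazomethyl ketone A7, and the carbenoid inserts into a benzylic O–CH2 hydrogen to give flavanone A6.
- **Merits:** ring C and C2 are made in one neutral step, and the O1–C2 bond is a trivial benzylation. It is the shortest ring-C closure of the four.
- **Weak points:** an acceptor-only carbenoid is unselective. Six-membered insertion competes with oxonium ylide formation at O1 and benzyl shift to a benzofuranone, with cyclopropanation of the trisubstituted alkene, and with addition to the electron-rich ring B. Enantiocontrol in chromanone-forming insertions is modest. A7 needs a crowded diazoketone and, again, a ring A that is already differentiated.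
- **Comparison:** the chosen plan uses a C2-forming step with better precedent for high selectivity and builds ring A itself, at the cost of two more steps for ring C.

Key step: step 13

## Route

Remarks on the chemistry:
- 3-Ethoxycyclobut-2-en-1-one (18) and both antipodes of t-BuPyOX are taken as purchased materials.
- The sense of induction in step 19 is taken from cyclic enones, where the (S)-ligand gives the (R)-β-aryl ketone; the same facial delivery to a chromone gives the (2R)-flavanone, so the (R)-ligand is specified for 2S. This assignment is by analogy and should be confirmed on a simple chromone before material is committed.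
- In names below, "chain" means (2R)-2-[(2R)-1-(tert-butyldiphenylsilyloxy)propan-2-yl]-5-methylhex-4-en-1-yl, attached through its C1 (C1'' of the target).

Step 1
Reactants: 1 methyl (S)-3-hydroxy-2-methylpropanoate
Product: 2 methyl (S)-3-(tert-butyldimethylsilyloxy)-2-methylpropanoate
Conditions: TBSCl, imidazole, CH2Cl2, 0 °C → rt
Reagents that add atoms: tert-butyldimethylsilyl chloride, CC(C)(C)[Si](C)(C)Cl
Why: Imidazole-assisted silylation of a primary alcohol; the silyl ether masks the hydroxyl through reduction and olefination and is removed again in step 4.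

Step 2
Reactants: 2 methyl (S)-3-(tert-butyldimethylsilyloxy)-2-methylpropanoate
Product: 3 (S)-3-(tert-butyldimethylsilyloxy)-2-methylpropanal
Conditions: i-Bu2AlH, CH2Cl2, −78 °C; aq. potassium sodium tartrate
Reagents that add atoms: none
Why: Partial ester reduction stops at the aluminium hemiacetal at low temperature and releases the aldehyde on work-up; the α-stereocentre is preserved by using the crude aldehyde at once.

Step 3
Reactants: 3 (S)-3-(tert-butyldimethylsilyloxy)-2-methylpropanal
Product: 4 methyl (2Z,4R)-5-(tert-butyldimethylsilyloxy)-4-methylpent-2-enoate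
Conditions: (CF3CH2O)2P(O)CH2CO2Me, KN(SiMe3)2, 18-crown-6, THF, −78 °C
Reagents that add atoms: methyl bis(2,2,2-trifluoroethoxy)phosphinylacetate, COC(=O)CP(=O)(OCC(F)(F)F)OCC(F)(F)F
Why: Still–Gennari olefination; the electron-poor phosphonate with a dissociated potassium counter-ion eliminates under kinetic control to the (Z)-enoate that lactonisation requires.

Step 4
Reactants: 4 methyl (2Z,4R)-5-(tert-butyldimethylsilyloxy)-4-methylpent-2-enoate
Product: 6 (R)-5-methyl-5,6-dihydro-2H-pyran-2-one, via hydroxy enoate 5 (not isolated)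
Conditions: CSA (cat.), MeOH, rt; then CH2Cl2, rt
Reagents that add atoms: none
Why: Acid methanolysis removes the silyl ether and the (Z)-δ-hydroxy enoate closes to the six-membered unsaturated lactone by transesterification; the stereocentre is not involved.

Step 5
Reactants: 6 (R)-5-methyl-5,6-dihydro-2H-pyran-2-one
Product: 7 (4R,5R)-5-methyl-4-vinyltetrahydro-2H-pyran-2-one (4,5-trans)
Conditions: CH2=CHMgBr, CuBr·SMe2 (10 mol %), Me3SiCl, THF, −78 → −40 °C; aq. NH4Cl
Reagents that add atoms: vinylmagnesium bromide, C=C[Mg]Br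
Why: Copper-catalysed conjugate addition of a Grignard reagent accelerated by Me3SiCl; the vinyl group enters axially on the half-chair anti to the C5 methyl group, as with 4-substituted cyclohexenones, so the future C2'' is set trans to C7''.

Step 6
Reactants: 7 (4R,5R)-5-methyl-4-vinyltetrahydro-2H-pyran-2-one
Product: 8 (4R,5R)-5-methyl-4-vinyltetrahydro-2H-pyran-2-ol (anomer mixture)
Conditions: i-Bu2AlH, CH2Cl2, −78 °C
Reagents that add atoms: none
Why: Low-temperature reduction of a lactone stops at the lactol; the vinyl group is inert to the hydride.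

Step 7
Reactants: 8 (4R,5R)-5-methyl-4-vinyltetrahydro-2H-pyran-2-ol
Product: 9 (2R,3R)-2,6-dimethyl-3-vinylhept-5-en-1-ol
Conditions: i-PrPPh3I, n-BuLi, THF, 0 °C; then 8, 0 °C → rt
Reagents that add atoms: isopropyltriphenylphosphonium iodide, CC(C)[P+](c1ccccc1)(c1ccccc1)c1ccccc1.[I-]
Why: Wittig olefination of the lactol through its open hydroxy-aldehyde form with excess non-stabilised ylide builds the trisubstituted alkene of the prenyl arm; the carbon next to the aldehyde is CH2, so nothing can epimerise.

Step 8
Reactants: 9 (2R,3R)-2,6-dimethyl-3-vinylhept-5-en-1-ol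
Product: 10 tert-butyl{[(2R,3R)-2,6-dimethyl-3-vinylhept-5-en-1-yl]oxy}diphenylsilane
Conditions: TBDPSCl, imidazole, DMF, rt
Reagents that add atoms: tert-butyldiphenylsilyl chloride, CC(C)(C)[Si](Cl)(c1ccccc1)c1ccccc1
Why: Silylation of the primary alcohol; the tert-butyldiphenylsilyl ether is chosen because it must survive the aqueous acid of step 16.

Step 9
Reactants: 10 tert-butyl{[(2R,3R)-2,6-dimethyl-3-vinylhept-5-en-1-yl]oxy}diphenylsilane
Product: 12 (3R,4R)-5-(tert-butyldiphenylsilyloxy)-4-methyl-3-(3-methylbut-2-en-1-yl)pentan-1-ol, via B-alkyl-9-BBN 11 (not isolated)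
Conditions: 9-BBN, THF, 0 °C → rt; then NaOH, H2O2, 0 °C
Reagents that add atoms: hydrogen peroxide, OO; 9-borabicyclo[3.3.1]nonane, C1CC2CCCC(C1)B2 (boron stays only in 11)
Why: Hydroboration–oxidation; 9-BBN reacts with the monosubstituted alkene far faster than with the trisubstituted one and places boron on the terminal carbon.

Step 10
Reactants: 12 (3R,4R)-5-(tert-butyldiphenylsilyloxy)-4-methyl-3-(3-methylbut-2-en-1-yl)pentan-1-ol
Product: 13 (3R,4R)-5-(tert-butyldiphenylsilyloxy)-4-methyl-3-(3-methylbut-2-en-1-yl)pentanal
Conditions: Dess–Martin periodinane, NaHCO3, CH2Cl2, 0 °C → rt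
Reagents that add atoms: none
Why: Dess–Martin oxidation of a primary alcohol under buffered conditions that leave the alkene and the silyl ether alone; the α-carbon is CH2.

Step 11
Reactants: 13 (3R,4R)-5-(tert-butyldiphenylsilyloxy)-4-methyl-3-(3-methylbut-2-en-1-yl)pentanal
Product: 14 tert-butyl{[(2R,3R)-2-methyl-3-(3-methylbut-2-en-1-yl)hex-5-yn-1-yl]oxy}diphenylsilane
Conditions: MeC(O)C(N2)P(O)(OMe)2, K2CO3, MeOH, 0 °C → rt
Reagents that add atoms: dimethyl (1-diazo-2-oxopropyl)phosphonate, COP(=O)(OC)C(=[N+]=[N-])C(C)=O
Why: Ohira–Bestmann (Seyferth–Gilbert) homologation; methanolysis of the reagent gives the diazomethylphosphonate anion, which turns the aldehyde into the terminal alkyne through an alkylidene carbene 1,2-shift.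

Step 12
Reactants: 14 tert-butyl{[(2R,3R)-2-methyl-3-(3-methylbut-2-en-1-yl)hex-5-yn-1-yl]oxy}diphenylsilane
Product: 17 tert-butyl{[(2R,3R)-2-methyl-3-(3-methylbut-2-en-1-yl)-6-(triisopropylsilyloxy)hex-5-yn-1-yl]oxy}diphenylsilane, via lithium acetylide 15 (not isolated), via lithium ynolate 16 (not isolated)
Conditions: n-BuLi, THF, −78 °C; t-BuOOLi (from t-BuOOH, LiN(SiMe3)2), −78 → 0 °C; i-Pr3SiOTf, −78 → 0 °C
Reagents that add atoms: tert-butyl hydroperoxide, CC(C)(C)OO; triisopropylsilyl trifluoromethanesulfonate, CC(C)[Si](OS(=O)(=O)C(F)(F)F)(C(C)C)C(C)C; n-butyllithium, [Li]CCCC (lithium stays only in 15 and 16)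
Why: Oxidation of a lithium acetylide by lithium tert-butyl peroxide (electrophilic oxygen transfer) gives the lithium ynolate, and the bulky silyl triflate reacts at oxygen to give the ynol silyl ether; both operations are established for alkyl acetylenes.

Step 13
Reactants: 17 tert-butyl{[(2R,3R)-2-methyl-3-(3-methylbut-2-en-1-yl)-6-(triisopropylsilyloxy)hex-5-yn-1-yl]oxy}diphenylsilane; 18 3-ethoxycyclobut-2-en-1-one
Product: 23 2-(chain)-5-ethoxy-3-(triisopropylsilyloxy)phenol, via 3-ethoxyvinylketene 19 (not isolated), via 4-vinylcyclobutenone 20 (not isolated), via dienylketene 21 (not isolated), via cyclohexadienone 22 (not isolated)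
Conditions: 18 (1.2 equiv), PhMe, 80 °C, then 110 °C (sealed tube)
Reagents that add atoms: none
Why: Danheiser benzannulation; the closest known cases are cyclobutenones with trialkylsiloxyalkynes giving resorcinol monosilyl ethers. Heat opens 18 by four-electron electrocyclic ring opening to 3-ethoxyvinylketene 19. The ketene adds [2+2] to the electron-rich alkyne, its carbonyl carbon bonding to the nucleophilic chain-bearing carbon of the ynol ether (C8a–C8) and its α-carbon to the oxygen-bearing carbon (C6–C7), to give 20. A second four-electron opening gives dienylketene 21, which closes ring A by thermal disrotatory six-electron electrocyclisation between the ketene carbon and the terminal methylene (C8a–C4a) to dienone 22, and tautomerisation gives phenol 23. No stereocentre is formed (the sp3 ring carbon of 20 is lost on ring opening) and the neutral conditions leave C2'' and C7'' untouched. The step needs regioselectivity in the [2+2] event, which the oxygen polarisation of the ynol ether secures, and chemoselectivity for the alkyne over the trisubstituted alkene, which follows from the far higher reactivity of a siloxyalkyne toward ketenes. The outcome is a ring A with free OH at C8a, silyl ether at C7, ethyl ether at C5 and the chain fixed at C8.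

Step 14
Reactants: 23 2-(chain)-5-ethoxy-3-(triisopropylsilyloxy)phenol
Product: 24 [3-ethoxy-5-(methoxymethoxy)-6-(chain)phenoxy]triisopropylsilane
Conditions: NaH, MeOCH2Cl, THF/DMF, 0 °C → rt
Reagents that add atoms: chloromethyl methyl ether, COCCl
Why: Williamson alkylation of the hindered phenoxide; the methoxymethyl ether is the directing group for step 15 and is removed again in step 16.

Step 15
Reactants: 24 [3-ethoxy-5-(methoxymethoxy)-6-(chain)phenoxy]triisopropylsilane
Product: 26 1-[6-ethoxy-2-(methoxymethoxy)-3-(chain)-4-(triisopropylsilyloxy)phenyl]ethan-1-one, via aryllithium 25 (not isolated)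
Conditions: n-BuLi, THF, 0 °C; then MeC(O)N(OMe)Me, −78 → 0 °C
Reagents that add atoms: N-methoxy-N-methylacetamide, CC(=O)N(C)OC; n-butyllithium, [Li]CCCC (lithium stays only in 25)
Why: Directed ortho-metalation; C4a–H is the only ring hydrogen between two coordinating alkoxy groups, whereas C6–H lies beside the bulky, weakly coordinating silyl ether. The aryllithium acylates the N-methoxy-N-methyl amide once because the chelated tetrahedral adduct persists until work-up.

Step 16
Reactants: 26 1-[6-ethoxy-2-(methoxymethoxy)-3-(chain)-4-(triisopropylsilyloxy)phenyl]ethan-1-one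
Product: 28 5-ethoxy-8-(chain)-7-(triisopropylsilyloxy)-4H-chromen-4-one, via enaminone 27 (not isolated)
Conditions: Me2NCH(OMe)2, PhMe, 110 °C; then HCl (3 M), MeOH/THF, rt
Reagents that add atoms: N,N-dimethylformamide dimethyl acetal, COC(OC)N(C)C
Why: Condensation of the methyl ketone with the amide acetal gives the enaminone and supplies C2; acid then removes the methoxymethyl group (assisted by the ortho carbonyl) and the phenol closes ring C by conjugate addition–elimination of dimethylamine (6-endo, O1–C2).

Step 17
Reactants: 29 4-bromo-3-methoxyphenol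
Product: 30 (4-bromo-3-methoxyphenoxy)triisopropylsilane
Conditions: i-Pr3SiCl, imidazole, DMF, rt
Reagents that add atoms: triisopropylsilyl chloride, CC(C)[Si](Cl)(C(C)C)C(C)C
Why: Silylation of the phenol; the triisopropylsilyl ether tolerates the organolithium of step 18 and the wet, mildly acidic catalysis of step 19.

Step 18
Reactants: 30 (4-bromo-3-methoxyphenoxy)triisopropylsilane
Product: 32 [2-methoxy-4-(triisopropylsilyloxy)phenyl]boronic acid, via aryllithium 31 (not isolated)
Conditions: n-BuLi, THF, −78 °C; B(Oi-Pr)3, −78 °C → rt; aq. NH4Cl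
Reagents that add atoms: triisopropyl borate, CC(C)OB(OC(C)C)OC(C)C; water, O; n-butyllithium, [Li]CCCC (lithium stays only in 31)
Why: Bromine–lithium exchange at −78 °C outruns ortho-lithiation; the aryllithium is trapped by the borate and mild hydrolysis gives the boronic acid without protodeboronation.

Step 19
Reactants: 28 5-ethoxy-8-(chain)-7-(triisopropylsilyloxy)-4H-chromen-4-one; 32 [2-methoxy-4-(triisopropylsilyloxy)phenyl]boronic acid
Product: 33 (2S)-5-ethoxy-8-(chain)-2-[2-methoxy-4-(triisopropylsilyloxy)phenyl]-7-(triisopropylsilyloxy)chroman-4-one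
Conditions: Pd(OCOCF3)2 (10 mol %), (R)-t-BuPyOX [(R)-4-tert-butyl-2-(pyridin-2-yl)-4,5-dihydrooxazole] (12 mol %), NH4PF6 (30 mol %), H2O (5 equiv), 32 (2.5 equiv), ClCH2CH2Cl, 60 °C
Reagents that add atoms: none
Why: Palladium-catalysed asymmetric conjugate addition of an arylboronic acid to a chromone: transmetalation to the cationic ligand-bound divalent palladium, insertion of C2=C3 into the aryl–palladium bond, and protonolysis of the palladium enolate by water. The tert-butyl group of the ligand fixes the orientation of the enone so that aryl is delivered to one face of C2; the chain stereocentres are too remote to interfere, so the new centre is under catalyst control and the (R)-ligand is chosen for 2S.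

Step 20
Reactants: 33 (2S)-5-ethoxy-8-(chain)-2-[2-methoxy-4-(triisopropylsilyloxy)phenyl]-7-(triisopropylsilyloxy)chroman-4-one
Product: 34 (2S)-5-hydroxy-8-(chain)-2-[2-methoxy-4-(triisopropylsilyloxy)phenyl]-7-(triisopropylsilyloxy)chroman-4-one
Conditions: MgI2·OEt2, PhMe/Et2O, 70 °C; dilute HCl work-up
Reagents that add atoms: none
Why: Chelation-assisted ether cleavage: magnesium bridges the C4 carbonyl and the C5 ether oxygen and iodide removes the ethyl group by SN2. The ring-B methyl ether has no such chelate, and this dealkylation is known to spare the alkene and the heterocycle in 5-O-alkyl-8-prenylflavanones.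

Step 21
Reactants: 34 (2S)-5-hydroxy-8-(chain)-2-[2-methoxy-4-(triisopropylsilyloxy)phenyl]-7-(triisopropylsilyloxy)chroman-4-one
Product: 35 (2S)-5,7-dihydroxy-8-{(2R)-2-[(2R)-1-hydroxypropan-2-yl]-5-methylhex-4-en-1-yl}-2-(4-hydroxy-2-methoxyphenyl)chroman-4-one
Conditions: HF·pyridine, pyridine/THF, 0 °C → rt
Reagents that add atoms: none
Why: Fluoride cleavage of the two aryl silyl ethers and the primary silyl ether under buffered, non-basic conditions, which avoids the base-induced opening of ring C that would epimerise C2.

## Compound list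

1 | methyl (S)-3-hydroxy-2-methylpropanoate | COC(=O)[C@@H](C)CO | starting material
2 | methyl (S)-3-(tert-butyldimethylsilyloxy)-2-methylpropanoate | COC(=O)[C@@H](C)CO[Si](C)(C)C(C)(C)C | intermediate
3 | (S)-3-(tert-butyldimethylsilyloxy)-2-methylpropanal | O=C[C@@H](C)CO[Si](C)(C)C(C)(C)C | intermediate
4 | methyl (2Z,4R)-5-(tert-butyldimethylsilyloxy)-4-methylpent-2-enoate | COC(=O)/C=C\[C@@H](C)CO[Si](C)(C)C(C)(C)C | intermediate
5 | methyl (2Z,4R)-5-hydroxy-4-methylpent-2-enoate (not isolated) | COC(=O)/C=C\[C@@H](C)CO | intermediate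
6 | (R)-5-methyl-5,6-dihydro-2H-pyran-2-one | O=C1C=C[C@@H](C)CO1 | intermediate
7 | (4R,5R)-5-methyl-4-vinyltetrahydro-2H-pyran-2-one | O=C1C[C@H](C=C)[C@@H](C)CO1 | intermediate
8 | (4R,5R)-5-methyl-4-vinyltetrahydro-2H-pyran-2-ol (anomer mixture) | OC1C[C@H](C=C)[C@@H](C)CO1 | intermediate
9 | (2R,3R)-2,6-dimethyl-3-vinylhept-5-en-1-ol | C=C[C@@H](CC=C(C)C)[C@@H](C)CO | intermediate
10 | tert-butyl{[(2R,3R)-2,6-dimethyl-3-vinylhept-5-en-1-yl]oxy}diphenylsilane | C=C[C@@H](CC=C(C)C)[C@@H](C)CO[Si](c1ccccc1)(c1ccccc1)C(C)(C)C | intermediate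
11 | B-alkyl-9-borabicyclo[3.3.1]nonane from terminal hydroboration of 10 (not isolated) | C1CC2CCCC(C1)B2CC[C@@H](CC=C(C)C)[C@@H](C)CO[Si](c1ccccc1)(c1ccccc1)C(C)(C)C | intermediate
12 | (3R,4R)-5-(tert-butyldiphenylsilyloxy)-4-methyl-3-(3-methylbut-2-en-1-yl)pentan-1-ol | OCC[C@@H](CC=C(C)C)[C@@H](C)CO[Si](c1ccccc1)(c1ccccc1)C(C)(C)C | intermediate
13 | (3R,4R)-5-(tert-butyldiphenylsilyloxy)-4-methyl-3-(3-methylbut-2-en-1-yl)pentanal | O=CC[C@@H](CC=C(C)C)[C@@H](C)CO[Si](c1ccccc1)(c1ccccc1)C(C)(C)C | intermediate
14 | tert-butyl{[(2R,3R)-2-methyl-3-(3-methylbut-2-en-1-yl)hex-5-yn-1-yl]oxy}diphenylsilane | C#CC[C@@H](CC=C(C)C)[C@@H](C)CO[Si](c1ccccc1)(c1ccccc1)C(C)(C)C | intermediate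
15 | lithium acetylide of 14 (not isolated) | [Li]C#CC[C@@H](CC=C(C)C)[C@@H](C)CO[Si](c1ccccc1)(c1ccccc1)C(C)(C)C | intermediate
16 | lithium ynolate, LiO–C≡C–CH2–chain core (not isolated) | [Li]OC#CC[C@@H](CC=C(C)C)[C@@H](C)CO[Si](c1ccccc1)(c1ccccc1)C(C)(C)C | intermediate
17 | tert-butyl{[(2R,3R)-2-methyl-3-(3-methylbut-2-en-1-yl)-6-(triisopropylsilyloxy)hex-5-yn-1-yl]oxy}diphenylsilane (siloxyalkyne) | CC(C)[Si](OC#CC[C@@H](CC=C(C)C)[C@@H](C)CO[Si](c1ccccc1)(c1ccccc1)C(C)(C)C)(C(C)C)C(C)C | intermediate
18 | 3-ethoxycyclobut-2-en-1-one | CCOC1=CC(=O)C1 | starting material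
19 | 3-ethoxybuta-1,3-dien-1-one (3-ethoxyvinylketene, not isolated) | C=C(OCC)C=C=O | intermediate
20 | 2-(chain)-4-(1-ethoxyvinyl)-3-(triisopropylsilyloxy)cyclobut-2-en-1-one (not isolated) | O=C1C(C[C@@H](CC=C(C)C)[C@@H](C)CO[Si](c2ccccc2)(c2ccccc2)C(C)(C)C)=C(O[Si](C(C)C)(C(C)C)C(C)C)C1C(OCC)=C | intermediate
21 | 2-(chain)-5-ethoxy-3-(triisopropylsilyloxy)hexa-1,3,5-trien-1-one (dienylketene, not isolated) | O=C=C(C[C@@H](CC=C(C)C)[C@@H](C)CO[Si](c1ccccc1)(c1ccccc1)C(C)(C)C)C(O[Si](C(C)C)(C(C)C)C(C)C)=CC(OCC)=C | intermediate
22 | 2-(chain)-5-ethoxy-3-(triisopropylsilyloxy)cyclohexa-2,4-dien-1-one (not isolated) | O=C1CC(OCC)=CC(O[Si](C(C)C)(C(C)C)C(C)C)=C1C[C@@H](CC=C(C)C)[C@@H](C)CO[Si](c2ccccc2)(c2ccccc2)C(C)(C)C | intermediate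
23 | 2-(chain)-5-ethoxy-3-(triisopropylsilyloxy)phenol | Oc1cc(OCC)cc(O[Si](C(C)C)(C(C)C)C(C)C)c1C[C@@H](CC=C(C)C)[C@@H](C)CO[Si](c2ccccc2)(c2ccccc2)C(C)(C)C | intermediate
24 | [3-ethoxy-5-(methoxymethoxy)-6-(chain)phenoxy]triisopropylsilane | COCOc1cc(OCC)cc(O[Si](C(C)C)(C(C)C)C(C)C)c1C[C@@H](CC=C(C)C)[C@@H](C)CO[Si](c2ccccc2)(c2ccccc2)C(C)(C)C | intermediate
25 | aryllithium of 24, lithiated between OCH2OMe and OEt (not isolated) | [Li]c1c(OCC)cc(O[Si](C(C)C)(C(C)C)C(C)C)c(C[C@@H](CC=C(C)C)[C@@H](C)CO[Si](c2ccccc2)(c2ccccc2)C(C)(C)C)c1OCOC | intermediate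
26 | 1-[6-ethoxy-2-(methoxymethoxy)-3-(chain)-4-(triisopropylsilyloxy)phenyl]ethan-1-one | CC(=O)c1c(OCC)cc(O[Si](C(C)C)(C(C)C)C(C)C)c(C[C@@H](CC=C(C)C)[C@@H](C)CO[Si](c2ccccc2)(c2ccccc2)C(C)(C)C)c1OCOC | intermediate
27 | (E)-3-(dimethylamino)-1-[6-ethoxy-2-(methoxymethoxy)-3-(chain)-4-(triisopropylsilyloxy)phenyl]prop-2-en-1-one (not isolated) | CN(C)/C=C/C(=O)c1c(OCC)cc(O[Si](C(C)C)(C(C)C)C(C)C)c(C[C@@H](CC=C(C)C)[C@@H](C)CO[Si](c2ccccc2)(c2ccccc2)C(C)(C)C)c1OCOC | intermediate
28 | 5-ethoxy-8-(chain)-7-(triisopropylsilyloxy)-4H-chromen-4-one | CCOc1cc(O[Si](C(C)C)(C(C)C)C(C)C)c(C[C@@H](CC=C(C)C)[C@@H](C)CO[Si](c2ccccc2)(c2ccccc2)C(C)(C)C)c2occc(=O)c12 | intermediate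
29 | 4-bromo-3-methoxyphenol | COc1cc(O)ccc1Br | starting material
30 | (4-bromo-3-methoxyphenoxy)triisopropylsilane | COc1cc(O[Si](C(C)C)(C(C)C)C(C)C)ccc1Br | intermediate
31 | [2-methoxy-4-(triisopropylsilyloxy)phenyl]lithium (not isolated) | COc1cc(O[Si](C(C)C)(C(C)C)C(C)C)ccc1[Li] | intermediate
32 | [2-methoxy-4-(triisopropylsilyloxy)phenyl]boronic acid | COc1cc(O[Si](C(C)C)(C(C)C)C(C)C)ccc1B(O)O | intermediate
33 | (2S)-5-ethoxy-8-(chain)-2-[2-methoxy-4-(triisopropylsilyloxy)phenyl]-7-(triisopropylsilyloxy)chroman-4-one | COc1cc(O[Si](C(C)C)(C(C)C)C(C)C)ccc1[C@@H]1CC(=O)c2c(OCC)cc(O[Si](C(C)C)(C(C)C)C(C)C)c(C[C@@H](CC=C(C)C)[C@@H](C)CO[Si](c3ccccc3)(c3ccccc3)C(C)(C)C)c2O1 | intermediate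
34 | (2S)-5-hydroxy-8-(chain)-2-[2-methoxy-4-(triisopropylsilyloxy)phenyl]-7-(triisopropylsilyloxy)chroman-4-one | COc1cc(O[Si](C(C)C)(C(C)C)C(C)C)ccc1[C@@H]1CC(=O)c2c(O)cc(O[Si](C(C)C)(C(C)C)C(C)C)c(C[C@@H](CC=C(C)C)[C@@H](C)CO[Si](c3ccccc3)(c3ccccc3)C(C)(C)C)c2O1 | intermediate
35 | (2S)-5,7-dihydroxy-8-{(2R)-2-[(2R)-1-hydroxypropan-2-yl]-5-methylhex-4-en-1-yl}-2-(4-hydroxy-2-methoxyphenyl)chroman-4-one | COc1cc(O)ccc1[C@@H]1CC(=O)c2c(O)cc(O)c(C[C@@H](CC=C(C)C)[C@@H](C)CO)c2O1 | target

## Step count and least certain steps

Total: 21 steps. Longest linear sequence: 19 steps (steps 1–16 and 19–21); steps 17–18 make the boronic acid.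

**Step 13 (key step).**
- What may go wrong: electrocyclic opening of the vinylogous ester 18 may be slow at temperatures where the siloxyalkyne starts to decompose; the cascade may stall at 20; and the product phenol may be O-acylated by the vinylketene.
- Fallback (sets out from 17, returns at 23): the same vinylketene is made without heat. Commercial ethyl 3-ethoxybut-2-enoate is saponified to (E)-3-ethoxybut-2-enoic acid F1 and converted with oxalyl chloride into (E)-3-ethoxybut-2-enoyl chloride F2. Slow addition of F2 to 17 and Et3N in PhMe at room temperature generates 19 by 1,4-dehydrochlorination and lets it add to the alkyne to give 20 in the cold; brief warming to 80 °C then carries 20 through 21 and 22 to 23.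

**Step 19.**
- What may go wrong: transmetalation of the ortho-methoxy, electron-rich boronic acid may be slow and lose to protodeboronation; the ortho substituent may erode facial selectivity; and β-hydride elimination from the palladium enolate may give the flavone.
- Fallback (sets out from 26, returns at 33): ring B is introduced as an aldehyde and C2 is sorted by reduction. Commercial 4-hydroxy-2-methoxybenzaldehyde is silylated to 2-methoxy-4-(triisopropylsilyloxy)benzaldehyde F3. Aldol condensation with the lithium enolate of 26 (LiN(SiMe3)2; then MsCl, Et3N) gives the (E)-chalcone F4. HCl/MeOH removes the methoxymethyl group and the 2'-hydroxychalcone is closed (NaOAc, EtOH) to the flavanone as a mixture of C2 epimers F5. Catalyst-controlled transfer hydrogenation with the antipode of RuCl(p-cymene)(TsDPEN) that reduces (2R)-flavanones faster (HCO2H/Et3N) converts the (2R)-epimer into the cis-flavan-4-ol F6, which is separated from the untouched (2S)-ketone 33.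

**Step 20.**
- What may go wrong: iodide displacement at the ethyl group is slower than at a methyl group and may need forcing; prolonged Lewis-acid exposure may then open the C2–O1 bond and erode C2.
- Fallback (sets out from 28, returns at 34): the ether is cleaved before C2 exists. Chromone 28 is de-ethylated under more forcing conditions (MgI2·OEt2 at higher temperature, or BCl3 at −78 °C) to the 5-hydroxychromone F7, and F7 is arylated with 32 under the conditions of step 19 to give 34 directly.

**Step 12.**
- What may go wrong: oxygen transfer from the peroxide to the acetylide may be incomplete; the ynolate may silylate at carbon to give a silylketene; and the siloxyalkyne may hydrolyse during purification.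
- Fallback (sets out from 13, returns at 17): the ynolate is made by ester homologation. Pinnick oxidation of 13 gives (3R,4R)-5-(tert-butyldiphenylsilyloxy)-4-methyl-3-(3-methylbut-2-en-1-yl)pentanoic acid F8, and Me3SiCHN2 gives its methyl ester F9. Kowalski homologation (CH2Br2, lithium 2,2,6,6-tetramethylpiperidide, THF, −78 °C; LiN(SiMe3)2; n-BuLi, −78 °C → rt) gives ynolate 16, which is trapped with i-Pr3SiCl to give 17.

**Step 16.**
- What may go wrong: the aqueous acid needed to remove the methoxymethyl group may add HCl or methanol across the trisubstituted alkene, or partly cleave the aryl silyl ether.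
- Fallback (sets out from 23, returns at 28, bypassing 24–27): ring C is built without organolithium or protic acid. Magnesium-mediated ortho-formylation of 23 (MgCl2, Et3N, paraformaldehyde, MeCN, reflux) gives the salicylaldehyde F10. Ethynylmagnesium bromide gives the propargylic alcohol F11. MnO2 oxidises it to the ynone F12, which closes to 28 with catalytic Et2NH by 6-endo addition of the phenol.

## Further compounds

F1 | step 13 | (E)-3-ethoxybut-2-enoic acid | CCO/C(C)=C/C(=O)O
F2 | step 13 | (E)-3-ethoxybut-2-enoyl chloride | CCO/C(C)=C/C(=O)Cl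
F3 | step 19 | 2-methoxy-4-(triisopropylsilyloxy)benzaldehyde | COc1cc(O[Si](C(C)C)(C(C)C)C(C)C)ccc1C=O
F4 | step 19 | (E)-1-[6-ethoxy-2-(methoxymethoxy)-3-(chain)-4-(triisopropylsilyloxy)phenyl]-3-[2-methoxy-4-(triisopropylsilyloxy)phenyl]prop-2-en-1-one | COc1cc(O[Si](C(C)C)(C(C)C)C(C)C)ccc1/C=C/C(=O)c1c(OCC)cc(O[Si](C(C)C)(C(C)C)C(C)C)c(C[C@@H](CC=C(C)C)[C@@H](C)CO[Si](c2ccccc2)(c2ccccc2)C(C)(C)C)c1OCOC
F5 | step 19 | 5-ethoxy-8-(chain)-2-[2-methoxy-4-(triisopropylsilyloxy)phenyl]-7-(triisopropylsilyloxy)chroman-4-one, mixture of C2 epimers | COc1cc(O[Si](C(C)C)(C(C)C)C(C)C)ccc1C1CC(=O)c2c(OCC)cc(O[Si](C(C)C)(C(C)C)C(C)C)c(C[C@@H](CC=C(C)C)[C@@H](C)CO[Si](c3ccccc3)(c3ccccc3)C(C)(C)C)c2O1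
F6 | step 19 | (2R)-2,4-cis-5-ethoxy-8-(chain)-2-[2-methoxy-4-(triisopropylsilyloxy)phenyl]-7-(triisopropylsilyloxy)chroman-4-ol | COc1cc(O[Si](C(C)C)(C(C)C)C(C)C)ccc1[C@H]1C[C@@H](O)c2c(OCC)cc(O[Si](C(C)C)(C(C)C)C(C)C)c(C[C@@H](CC=C(C)C)[C@@H](C)CO[Si](c3ccccc3)(c3ccccc3)C(C)(C)C)c2O1
F7 | step 20 | 5-hydroxy-8-(chain)-7-(triisopropylsilyloxy)-4H-chromen-4-one | O=c1ccoc2c(C[C@@H](CC=C(C)C)[C@@H](C)CO[Si](c3ccccc3)(c3ccccc3)C(C)(C)C)c(O[Si](C(C)C)(C(C)C)C(C)C)cc(O)c12
F8 | step 12 | (3R,4R)-5-(tert-butyldiphenylsilyloxy)-4-methyl-3-(3-methylbut-2-en-1-yl)pentanoic acid | OC(=O)C[C@@H](CC=C(C)C)[C@@H](C)CO[Si](c1ccccc1)(c1ccccc1)C(C)(C)C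
F9 | step 12 | methyl (3R,4R)-5-(tert-butyldiphenylsilyloxy)-4-methyl-3-(3-methylbut-2-en-1-yl)pentanoate | COC(=O)C[C@@H](CC=C(C)C)[C@@H](C)CO[Si](c1ccccc1)(c1ccccc1)C(C)(C)C
F10 | step 16 | 6-ethoxy-2-hydroxy-3-(chain)-4-(triisopropylsilyloxy)benzaldehyde | O=Cc1c(O)c(C[C@@H](CC=C(C)C)[C@@H](C)CO[Si](c2ccccc2)(c2ccccc2)C(C)(C)C)c(O[Si](C(C)C)(C(C)C)C(C)C)cc1OCC
F11 | step 16 | 1-[6-ethoxy-2-hydroxy-3-(chain)-4-(triisopropylsilyloxy)phenyl]prop-2-yn-1-ol | C#CC(O)c1c(O)c(C[C@@H](CC=C(C)C)[C@@H](C)CO[Si](c2ccccc2)(c2ccccc2)C(C)(C)C)c(O[Si](C(C)C)(C(C)C)C(C)C)cc1OCC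
F12 | step 16 | 1-[6-ethoxy-2-hydroxy-3-(chain)-4-(triisopropylsilyloxy)phenyl]prop-2-yn-1-one | C#CC(=O)c1c(O)c(C[C@@H](CC=C(C)C)[C@@H](C)CO[Si](c2ccccc2)(c2ccccc2)C(C)(C)C)c(O[Si](C(C)C)(C(C)C)C(C)C)cc1OCC
A1 | alternative 1 | trans-3-{hydroxy[2,4,6-tris(methoxymethoxy)phenyl]methyl}-4-methyldihydrofuran-2(3H)-one (carbinol epimers) | OC(c1c(OCOC)cc(OCOC)cc1OCOC)[C@H]1C(=O)OC[C@@H]1C
A2 | alternative 1 | furan-2(5H)-one | O=C1C=CCO1
A3 | alternative 1 | 2,4,6-tris(methoxymethoxy)benzaldehyde | O=Cc1c(OCOC)cc(OCOC)cc1OCOC
A4 | alternative 2 | (2S)-2,4-cis-flavan-4-ol, tris(methoxymethyl) ether and tert-butyldimethylsilyl ether | COc1cc(OCOC)ccc1[C@@H]1C[C@H](O)c2c(OCOC)cc(OCOC)c(C[C@@H](CC=C(C)C)[C@@H](C)CO[Si](C)(C)C(C)(C)C)c2O1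
A5 | alternative 2 | anti-1,3-diol with bromine at C8a, open-chain precursor of A4 | COc1cc(OCOC)ccc1[C@@H](O)C[C@H](O)c1c(OCOC)cc(OCOC)c(C[C@@H](CC=C(C)C)[C@@H](C)CO[Si](C)(C)C(C)(C)C)c1Br
A6 | alternative 3 | (2S)-flavanone, tris(triisopropylsilyl) ether and tert-butyldimethylsilyl ether of the target | COc1cc(O[Si](C(C)C)(C(C)C)C(C)C)ccc1[C@@H]1CC(=O)c2c(O[Si](C(C)C)(C(C)C)C(C)C)cc(O[Si](C(C)C)(C(C)C)C(C)C)c(C[C@@H](CC=C(C)C)[C@@H](C)CO[Si](C)(C)C(C)(C)C)c2O1
A7 | alternative 3 | aryl diazomethyl ketone carrying the ring-B benzyl ether on the C8a oxygen | COc1cc(O[Si](C(C)C)(C(C)C)C(C)C)ccc1COc1c(C(=O)C=[N+]=[N-])c(O[Si](C(C)C)(C(C)C)C(C)C)cc(O[Si](C(C)C)(C(C)C)C(C)C)c1C[C@@H](CC=C(C)C)[C@@H](C)CO[Si](C)(C)C(C)(C)C
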